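At 15 min, the time at which the flasks are read, we expect the X reading to follow a line whose slope the earlier runs already show.

| flask | L | E | temperature | remark | time |
|---|---|---|---|---|---|
| oak | 2 M | 2.8 M | 95 °C | run made earlier |  |
| maple | 2 M | 2.8 M | 128 °C | run made earlier |  |
| grey | 2.0 M | 2.00 M | 140 °C |  | 15 min |
| ochre | 2.0 M | 2.00 M | 110 °C |  | 15 min |
| red | 2.0 M | 2.00 M |  | at 80 °C until 3.0 min, from then on at 140 °C | 15 min |
| violet | 2.0 M | 2.00 M | 80 °C |  | 15 min |

| run | time / min | X / % |
|---|---|---|
| oak | 12.0 | 3.5 |
| oak | 25.0 | 15.3 |
| oak | 40.0 | 29.1 |
| oak | 50.0 | 33.7 |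
| oak | 60.0 | 38.7 |
| oak | 80.0 | 40.6 |
| oak | 90.0 | 42.4 |
| maple | 2.50 | 2.2 |
| maple | 5.00 | 4.6 |
| maple | 8.00 | 8.0 |
| maple | 10.0 | 10.2 |
| maple | 15.0 | 13.9 |
| maple | 20.0 | 18.6 |

(standard deviation of a reading: 0.5 percentage points)

* the flask that comes out highest in amount of X, in percent of the L charged, or "all alike" when all lie within 1.5 percentage points (grey / ochre / red / violet / all alike)
* X at the end, in percent of the L charged, grey
* X at the end, in percent of the L charged, ochre
* X at the end, in percent of the L charged, red
* X at the end, in percent of the L charged, violet

- solid, in amounts per volume of the solution: E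
- at the start none of E is in solution

From its first to its third reading the oak run climbs by 0.00914 /min, as a fraction of the L charged, and the hotter maple run climbs by 0.00930 /min, which we call the feed slope: the X gained per minute once the line is running. Since the two slopes stand level, we read a rate-limiting step that hardly feels temperature, the dissolving of solid E, and a constant rate integrates to X = slope × time. This main step alone gives 13.9% at the time of reading, and we assume that the slope holds at 2.00 M of E, though both runs charged 2.8 M.

The next process is a lag. The line through the oak readings meets zero at 8.17 min, whereas the maple readings show no lag that we can tell from the 0.538 min to which one scatter on the slope amounts. Ochre lies near the middle of those temperatures, so we take their geometric mean, 2.10 min, and reckon 12.0% for ochre. One equal step down from oak puts the lag of violet near 31.9 min, longer than the run, so we expect violet to show just the foot of the curve. Grey keeps 13.9%, and we put red level with it, since we take the feed to run during its cold 3.0 min.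

Last comes the rest. The oak readings flatten near 42.4%, well above our numbers, so we subtract nothing, although grey lies hotter than both earlier runs. We therefore expect grey and red on top.

The forecast, lower than ours for grey and ochre, says “If dissolution scales with the solid loading, the slope at 2.0 M E is about 0.66 %/min” and gives 10% for grey, 8.6% for ochre, 9.8% for red and 1.6% for violet, with grey highest.

The flasks give 10.4% in grey, 14.7% in ochre, 10.5% in red and 1.00% in violet, so ochre comes out highest, 2.7 percentage points above our ochre, while grey lies 3.5 points under the feed slope's 13.9%, with Q at 55.4% in grey against 10.7% in ochre.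

    Z ⇌ X (K = 1.50, k = 0.0350 /min, Ea = 109 kJ/mol, ΔH = −15.0 kJ/mol)
    L + J → Z (k = 0.0160 /M/min, Ea = 90.0 kJ/mol)
    J ⇌ D (K = 1.00, k = 0.380 /min, Ea = 102 kJ/mol, ΔH = −37.0 kJ/mol)
    E ⇌ J, rate k4*(cs4 - [J]) while solid is left; crystals form when [J] > cs4 (solubility = 1.80 M, k = 0.0450 /min)
    L + Z → Q (k = 0.00290 /M/min, Ea = 89.0 kJ/mol)
    (constants at 80 °C)

In red at 7.50 min, at 140 °C, the making of X from Z, forward step alone, has a half-life of 0.0902 min, far shorter than the 2.4 min of Z by the loss of L + Z to Q, and X stands to Z at 0.710, beside the 0.714 of that step's equilibrium constant in grey at the same temperature. Red read at 1.0 h holds 14.6% of X against the 55.8% of the slope, with L at 0%.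

The readings are calculated from invented constants; noise was put on by code.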